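The readings were generated by integration for substances that don't exist, and the scatter is random.

The gamma run cannot show me the peak of target, because its readings stop at 6.00 min with target still rising, from 18 % to 24 %.

- gamma: substrate 0.20 M; free catalyst 0.29 mM; run made earlier
- flask: substrate 0.10 M; free catalyst 0.29 mM; time 30 min

gamma run (percent of the substrate charged)

| time / min | target / % | substrate / % |
|---|---|---|
| 0.500 | 8 | 92 |
| 1.00 | 12 | 85 |
| 2.50 | 18 | 64 |
| 6.00 | 24 | 44 |

(standard deviation of a reading: 2 percentage points)



- the best time, 30 min at the latest, for target
- the amount of target, in percent of the substrate charged, at that time

The flask holds half the substrate of gamma at the same free catalyst. I therefore assume steps first order in substrate and take the percentages of gamma as those of the flask, though one run cannot test that.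

What then stops target? In gamma, [target]/[substrate] climbs from 0.281 to 0.545; I call this the pair ratio, target over substrate at one moment. If target forms from substrate and returns to it and goes nowhere else, target rises while the pair ratio lies below its equilibrium value and stops on reaching it. Target itself still rises up to the last reading, so on that picture the pair ratio there, 0.545 as a reading, lies below its equilibrium value, which gamma does not give. I therefore place the peak after 6.00 min, near 24 % or a little over, with a scatter of 2 percentage points.

The forecast gives 24 % at 6 min; I share its height but put the time later. It warns: “The order is untested, so the time is uncertain.”

The flask gives 24.9 % at 9.65 min.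

    2 free catalyst → spent catalyst (k = 5.90 M⁻¹ s⁻¹)
    substrate + free catalyst ⇌ isomer of the product + free catalyst, rate k2*[substrate]*[free catalyst] forward; the back reaction follows from the equilibrium constant (K = 18.0, k = 6.30 M⁻¹ s⁻¹)
    substrate ⇌ target (K = 0.630, k = 0.00160 s⁻¹)

At that best time the pair ratio in the flask is 0.630, level with the equilibrium constant of substrate ⇌ target, 0.63. A neighbouring flask, alike but charged with 7.2 × 10⁻⁴ M free catalyst, has a pair ratio of 0.674 at 30.0 min, above that constant. Its target, 19.6 % at its highest, has come down to 14.9 %.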